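The route rests on leaving out the outer ring A hydroxyl: the macrocycle is built with ring A as a simple 3‑aryloxy‑4‑hydroxy unit and the third oxygen is added last. Ring A of the target has three adjacent oxygenated carbons (C–OAr to ring B, central C–OH, outer C–OH), and the outer carbon is the only C–H ortho to the central oxygen. A di‑tert‑butylsilanol on that oxygen therefore steers Pd‑catalysed C–H oxygenation to this single carbon, forming the last ring A C–O bond and a temporary dioxasilole ring in one operation. The precursor is the 17‑membered bis(bibenzyl) macrocycle bearing the ring A silanol ether and a ring C methyl ether.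

Key step: step 13

Ring labels: A = trioxygenated ring, B = para‑linked ring, C = ring carrying one OH (OMe in the intermediates), D = unsubstituted ortho‑linked ring.
Assumption: the target has no stereocentre; the alkene geometry of 9 and 14 is left undefined because both double bonds are hydrogenated.

Step 1
Reactants: 1 3,4‑dihydroxybenzaldehyde
Product: 2 4‑(benzyloxy)‑3‑hydroxybenzaldehyde
Conditions: BnCl, NaHCO3, NaI (cat.), DMF, 40 °C
Reagents that add atoms: benzyl chloride, ClCc1ccccc1
Why: Williamson etherification in which the weak base ionizes only the more acidic 4‑OH (para to the formyl group), so that oxygen is benzylated selectively.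

Step 2
Reactants: 2 4‑(benzyloxy)‑3‑hydroxybenzaldehyde
Product: 3 2‑(benzyloxy)‑5‑(1,3‑dioxolan‑2‑yl)phenol
Conditions: ethylene glycol, p‑TsOH (cat.), toluene, reflux (Dean–Stark)
Reagents that add atoms: ethylene glycol, OCCO
Why: Acid‑catalysed acetalization with azeotropic water removal masks the ring A aldehyde, so that ring B later carries the only free aldehyde; phenol and benzyl ether tolerate catalytic acid.

Step 3
Reactants: 3 2‑(benzyloxy)‑5‑(1,3‑dioxolan‑2‑yl)phenol; 4 4‑fluorobenzaldehyde
Product: 5 4‑[2‑(benzyloxy)‑5‑(1,3‑dioxolan‑2‑yl)phenoxy]benzaldehyde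
Conditions: K2CO3, DMF, 120 °C
Reagents that add atoms: none
Why: Nucleophilic aromatic substitution (SNAr) of the para‑formyl‑activated fluoride by the ring A phenoxide; the acetal is inert to carbonate base.

Step 4
Reactants: 6 o‑vanillin (2‑hydroxy‑3‑methoxybenzaldehyde)
Product: 7 2‑(hydroxymethyl)‑6‑methoxyphenol
Conditions: NaBH4, MeOH, 0 °C
Reagents that add atoms: none
Why: Borohydride reduction of the aldehyde to the benzylic alcohol, leaving the phenol untouched.

Step 5
Reactants: 7 2‑(hydroxymethyl)‑6‑methoxyphenol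
Product: 8 (2‑hydroxy‑3‑methoxybenzyl)triphenylphosphonium bromide
Conditions: PPh3·HBr, MeCN, reflux
Reagents that add atoms: triphenylphosphine hydrobromide, [Br-].c1ccc(cc1)[PH+](c1ccccc1)c1ccccc1
Why: Acid‑mediated substitution of an ortho‑hydroxybenzyl alcohol by triphenylphosphine is the standard preparation of 2‑hydroxybenzylphosphonium salts and needs no phenol protection.

Step 6
Reactants: 5 4‑[2‑(benzyloxy)‑5‑(1,3‑dioxolan‑2‑yl)phenoxy]benzaldehyde; 8 (2‑hydroxy‑3‑methoxybenzyl)triphenylphosphonium bromide
Product: 9 2‑{2‑[4‑(2‑(benzyloxy)‑5‑(1,3‑dioxolan‑2‑yl)phenoxy)phenyl]ethenyl}‑6‑methoxyphenol (E/Z mixture)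
Conditions: KOt‑Bu (2.2 equiv), THF, 0 °C; then 5, 0 °C → rt
Reagents that add atoms: none
Why: Wittig olefination in which two equivalents of base generate the phenoxide ylide, which condenses with the only free aldehyde (ring B); the E/Z mixture is taken on because the alkene is hydrogenated next.

Step 7
Reactants: 9 2‑{2‑[4‑(2‑(benzyloxy)‑5‑(1,3‑dioxolan‑2‑yl)phenoxy)phenyl]ethenyl}‑6‑methoxyphenol
Product: 10 2‑{2‑[4‑(2‑(benzyloxy)‑5‑(1,3‑dioxolan‑2‑yl)phenoxy)phenyl]ethyl}‑6‑methoxyphenol
Conditions: H2 (4 bar), RhCl(PPh3)3 (5 mol %), toluene/EtOH, 50 °C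
Reagents that add atoms: none
Why: Homogeneous hydrogenation with RhCl(PPh3)3 saturates the disubstituted alkene but does not hydrogenolyse the aryl benzyl ether or affect the acetal.

Step 8
Reactants: 10 2‑{2‑[4‑(2‑(benzyloxy)‑5‑(1,3‑dioxolan‑2‑yl)phenoxy)phenyl]ethyl}‑6‑methoxyphenol; 11 2‑fluorobenzaldehyde
Product: 13 4‑(benzyloxy)‑3‑{4‑[2‑(2‑(2‑formylphenoxy)‑3‑methoxyphenyl)ethyl]phenoxy}benzaldehyde (open‑chain dialdehyde), via acetal aldehyde 12 (not isolated)
Conditions: Cs2CO3, DMF, 120 °C; then 2 M HCl, THF, rt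
Reagents that add atoms: water, O
Why: SNAr of the doubly ortho‑substituted ring C phenoxide on the ortho‑formyl‑activated fluoride, followed by acid hydrolysis of the dioxolane; Cs2CO3 is chosen to help the hindered phenoxide.

Step 9
Reactants: 13 open‑chain dialdehyde
Product: 14 macrocyclic stilbene (ring A benzyl ether, ring C methyl ether, CH=CH bridge between rings D and A)
Conditions: TiCl4, Zn, pyridine, THF, reflux; 13 added by syringe pump (high dilution)
Reagents that add atoms: none
Why: Intramolecular McMurry coupling, in which low‑valent titanium reductively joins the two aryl aldehydes while slow addition favours ring closure over oligomerization; ethers are tolerated.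

Step 10
Reactants: 14 macrocyclic stilbene
Product: 15 macrocyclic ring A monophenol (ring C methyl ether, both bridges CH2CH2)
Conditions: H2 (1 atm), Pd/C, EtOAc/MeOH, rt
Reagents that add atoms: none
Why: Heterogeneous catalytic hydrogenation saturates the stilbene and hydrogenolyses the benzyl ether in one operation; diaryl ethers and the methyl ether are stable.

Step 11
Reactants: 15 macrocyclic ring A monophenol
Product: 16 ring A di‑tert‑butylsilyl (Si–H) ether of the macrocycle
Conditions: t‑Bu2SiHCl, imidazole, DMAP (cat.), DMF, 50 °C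
Reagents that add atoms: di‑tert‑butylchlorosilane, CC(C)(C)[SiH](Cl)C(C)(C)C
Why: Silylation of the only free phenol with a hindered chlorosilane under nucleophilic catalysis, keeping the Si–H bond for the next step.

Step 12
Reactants: 16 ring A di‑tert‑butylsilyl (Si–H) ether
Product: 18 ring A di‑tert‑butylsilanol ether of the macrocycle (Ar–O–Si(t‑Bu)2–OH), via bromosilane 17 (not isolated)
Conditions: NBS (1.05 equiv), CH2Cl2, 0 °C; then H2O, NaHCO3, rt
Reagents that add atoms: water, O
Why: Si–H bromination with NBS followed by hydrolysis of the Si–Br bond is the established conversion of di‑tert‑butyl(aryloxy)hydrosilanes into silanols; one equivalent at 0 °C in CH2Cl2 limits ring bromination.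

Step 13
Reactants: 18 ring A di‑tert‑butylsilanol ether of the macrocycle
Product: 20 macrocyclic silicon‑bridged catechol (2,2‑di‑tert‑butyl‑1,3,2‑dioxasilole fused to ring A), via ortho‑acetoxy silanol 19 (not isolated)
Conditions: Pd(OPiv)2 (5 mol %), PhI(OAc)2 (2 equiv), toluene, 100 °C
Reagents that add atoms: (diacetoxyiodo)benzene, CC(=O)OI(OC(C)=O)c1ccccc1
Why: The silanol oxygen coordinates divalent palladium and pivalate‑assisted concerted metalation–deprotonation at the one free ring A C–H ortho to the silyloxy carbon gives a six‑membered palladacycle, which PhI(OAc)2 oxidizes to tetravalent palladium before C–OAc reductive elimination delivers acetoxy silanol 19. The acid present (AcOH, PivOH) then promotes intramolecular transesterification, the new aryl oxygen closing onto silicon with loss of acetic acid, so the dioxasilole ring forms by a 5‑exo substitution at silicon. The closest known reaction type is the silanol‑directed Pd(OPiv)2/PhI(OAc)2 ortho C–H oxygenation of phenols to silicon‑protected catechols. No stereocentre is created. The step needs site selectivity among many electron‑rich aryl C–H bonds: the tether reaches only the two ortho carbons of ring A, one of which already bears the ring B aryloxy group, and palladation of ring B would require a nine‑membered palladacycle. Ring C stays as its methyl ether so that no second phenol is silylated or oxidized by the iodine reagent.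

Step 14
Reactants: 20 macrocyclic silicon‑bridged catechol
Product: 21 macrocyclic ring A catechol (ring C methyl ether)
Conditions: Bu4NF, AcOH, THF, 0 °C → rt
Reagents that add atoms: none
Why: Fluoride‑induced cleavage of both Si–O bonds (desilylation), with acetic acid buffering to protect the electron‑rich catechol from base‑promoted air oxidation.

Step 15
Reactants: 21 macrocyclic ring A catechol (ring C methyl ether)
Product: 22 target CNP0290892.0
Conditions: BBr3 (excess), CH2Cl2, −78 °C → rt; then H2O
Reagents that add atoms: none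
Why: Lewis‑acid demethylation of the aryl methyl ether with BBr3; diaryl ether bonds are inert and excess reagent compensates for complexation by the free phenols.

Compound list
1 | 3,4‑dihydroxybenzaldehyde | O=Cc1ccc(O)c(O)c1 | starting material
2 | 4‑(benzyloxy)‑3‑hydroxybenzaldehyde | O=Cc1ccc(OCc2ccccc2)c(O)c1 | intermediate
3 | 2‑(benzyloxy)‑5‑(1,3‑dioxolan‑2‑yl)phenol | Oc1cc(C2OCCO2)ccc1OCc1ccccc1 | intermediate
4 | 4‑fluorobenzaldehyde | O=Cc1ccc(F)cc1 | starting material
5 | 4‑[2‑(benzyloxy)‑5‑(1,3‑dioxolan‑2‑yl)phenoxy]benzaldehyde | O=Cc1ccc(Oc2cc(C3OCCO3)ccc2OCc2ccccc2)cc1 | intermediate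
6 | o‑vanillin (2‑hydroxy‑3‑methoxybenzaldehyde) | COc1cccc(C=O)c1O | starting material
7 | 2‑(hydroxymethyl)‑6‑methoxyphenol | COc1cccc(CO)c1O | intermediate
8 | (2‑hydroxy‑3‑methoxybenzyl)triphenylphosphonium bromide | COc1cccc(C[P+](c2ccccc2)(c2ccccc2)c2ccccc2)c1O.[Br-] | intermediate
9 | 2‑{2‑[4‑(2‑(benzyloxy)‑5‑(1,3‑dioxolan‑2‑yl)phenoxy)phenyl]ethenyl}‑6‑methoxyphenol, E/Z mixture | COc1cccc(C=Cc2ccc(Oc3cc(C4OCCO4)ccc3OCc3ccccc3)cc2)c1O | intermediate
10 | 2‑{2‑[4‑(2‑(benzyloxy)‑5‑(1,3‑dioxolan‑2‑yl)phenoxy)phenyl]ethyl}‑6‑methoxyphenol | COc1cccc(CCc2ccc(Oc3cc(C4OCCO4)ccc3OCc3ccccc3)cc2)c1O | intermediate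
11 | 2‑fluorobenzaldehyde | O=Cc1ccccc1F | starting material
12 | acetal aldehyde: 2‑{2‑[2‑(4‑{2‑(benzyloxy)‑5‑(1,3‑dioxolan‑2‑yl)phenoxy}phenyl)ethyl]‑6‑methoxyphenoxy}benzaldehyde | COc1cccc(CCc2ccc(Oc3cc(C4OCCO4)ccc3OCc3ccccc3)cc2)c1Oc1ccccc1C=O | intermediate
13 | open‑chain dialdehyde: 4‑(benzyloxy)‑3‑{4‑[2‑(2‑(2‑formylphenoxy)‑3‑methoxyphenyl)ethyl]phenoxy}benzaldehyde | COc1cccc(CCc2ccc(Oc3cc(C=O)ccc3OCc3ccccc3)cc2)c1Oc1ccccc1C=O | intermediate
14 | macrocyclic stilbene, ring A benzyl ether, ring C methyl ether, CH=CH between rings D and A (geometry undefined) | C(c1ccccc1)Oc1ccc2cc1Oc1ccc(cc1)CCc1cccc(OC)c1Oc1ccccc1C=C2 | intermediate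
15 | macrocyclic ring A monophenol, ring C methyl ether | Oc1ccc2cc1Oc1ccc(cc1)CCc1cccc(OC)c1Oc1ccccc1CC2 | intermediate
16 | ring A di‑tert‑butylsilyl (Si–H) ether of 15 | CC(C)(C)[SiH](C(C)(C)C)Oc1ccc2cc1Oc1ccc(cc1)CCc1cccc(OC)c1Oc1ccccc1CC2 | intermediate
17 | ring A bromo(di‑tert‑butyl)silyl ether | CC(C)(C)[Si](Br)(C(C)(C)C)Oc1ccc2cc1Oc1ccc(cc1)CCc1cccc(OC)c1Oc1ccccc1CC2 | intermediate
18 | ring A di‑tert‑butylsilanol ether (key‑step precursor) | CC(C)(C)[Si](O)(C(C)(C)C)Oc1ccc2cc1Oc1ccc(cc1)CCc1cccc(OC)c1Oc1ccccc1CC2 | intermediate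
19 | ortho‑acetoxy silanol (acetate on the outer ring A carbon) | CC(=O)Oc1cc2cc(Oc3ccc(cc3)CCc3cccc(OC)c3Oc3ccccc3CC2)c1O[Si](O)(C(C)(C)C)C(C)(C)C | intermediate
20 | macrocyclic silicon‑bridged catechol (key‑step product) | CC(C)(C)[Si]4(C(C)(C)C)Oc1cc2cc(c1O4)Oc1ccc(cc1)CCc1cccc(OC)c1Oc1ccccc1CC2 | intermediate
21 | macrocyclic ring A catechol, ring C methyl ether | Oc1cc2cc(c1O)Oc1ccc(cc1)CCc1cccc(OC)c1Oc1ccccc1CC2 | intermediate
22 | CNP0290892.0 | Oc1cc2cc(c1O)Oc1ccc(cc1)CCc1cccc(O)c1Oc1ccccc1CC2 | target

Total step count: 15. Longest linear sequence: 13 steps (steps 1–3 and 6–15, from 1 to 22); steps 4–5 form a two‑step side branch.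

Steps most likely to fail

Step 13. The hypervalent iodine oxidant may attack the electron‑rich macrocycle without direction, or palladation may stall in the crowded pocket next to the ring B aryloxy group, so conversion to the silacycle may be poor. The fallback sets out from phenol 15. Magnesium‑mediated ortho‑formylation (MgCl2, Et3N, paraformaldehyde, MeCN, reflux) places a formyl group on the only free carbon ortho to the ring A phenol, giving the macrocyclic salicylaldehyde F1. Dakin oxidation (H2O2, NaOH, THF/H2O, 0 °C, under argon) converts the formyl group into a hydroxyl group and delivers catechol 21, where the route resumes at step 15.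

Step 9. Intermolecular carbonyl coupling to oligomers, or arrest at the pinacol stage, may outrun closure of the 17‑membered ring. The fallback sets out from dialdehyde 13. Reduction with NaBH4 gives the bis(benzylic) diol F2, and PBr3 converts it into the bis(benzyl bromide) F3. Intramolecular Wurtz coupling (sodium, tetraphenylethene, THF, high dilution) forms the saturated CH2CH2 bridge directly to give the benzyl‑protected saturated macrocycle F4. Hydrogenolysis (H2, Pd/C) then gives phenol 15, where the route resumes at step 11.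

Step 6. Ylide formation from the phenoxide–phosphonium zwitterion may be incomplete, or triphenylphosphine may be lost from it (ortho‑quinone methide formation), leaving the aldehyde unconsumed. The fallback reverses the roles of the partners and sets out from aldehyde 5. Reduction with NaBH4 gives the benzylic alcohol F5, an Appel reaction (CBr4, PPh3, CH2Cl2, 0 °C) gives the benzylic bromide F6, and PPh3 in toluene at 80 °C gives the ring B phosphonium bromide F7. Wittig reaction of F7 with o‑vanillin 6 (KOt‑Bu, 2.2 equiv, THF) returns to stilbene 9, where the route resumes at step 7.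

Further compounds
F1 | step 13 | macrocyclic salicylaldehyde (formyl on the outer ring A carbon of 15) | O=Cc1cc2cc(c1O)Oc1ccc(cc1)CCc1cccc(OC)c1Oc1ccccc1CC2
F2 | step 9 | open‑chain diol from reduction of 13 | COc1cccc(CCc2ccc(Oc3cc(CO)ccc3OCc3ccccc3)cc2)c1Oc1ccccc1CO
F3 | step 9 | open‑chain bis(benzyl bromide) | COc1cccc(CCc2ccc(Oc3cc(CBr)ccc3OCc3ccccc3)cc2)c1Oc1ccccc1CBr
F4 | step 9 | saturated macrocycle with ring A benzyl ether | C(c1ccccc1)Oc1ccc2cc1Oc1ccc(cc1)CCc1cccc(OC)c1Oc1ccccc1CC2
F5 | step 6 | {4‑[2‑(benzyloxy)‑5‑(1,3‑dioxolan‑2‑yl)phenoxy]phenyl}methanol | OCc1ccc(Oc2cc(C3OCCO3)ccc2OCc2ccccc2)cc1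
F6 | step 6 | 2‑{4‑(benzyloxy)‑3‑[4‑(bromomethyl)phenoxy]phenyl}‑1,3‑dioxolane | BrCc1ccc(Oc2cc(C3OCCO3)ccc2OCc2ccccc2)cc1
F7 | step 6 | {4‑[2‑(benzyloxy)‑5‑(1,3‑dioxolan‑2‑yl)phenoxy]benzyl}triphenylphosphonium bromide | [Br-].c1ccc(cc1)[P+](Cc1ccc(Oc2cc(C3OCCO3)ccc2OCc2ccccc2)cc1)(c1ccccc1)c1ccccc1
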